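## Retrosynthetic overview
1. Last step (key step): three C–O bonds form in one oxidative operation. These are the phenol O (from an aryl–B bond) and C9–O and C8–O of the anti-diol, made from the C8=C9 alkene by α-face epoxidation and then water attack at C8 with inversion.
2. The ester C6–O bond comes from jaeschkeanadiol and 4-(pinacolboryl)benzoic acid, which serves as a latent 4-hydroxybenzoate.
3. The C4–isopropyl bond comes from Grignard addition to the bicyclic 4-ketone from the α-face.
4. The seven-membered ring (ring B) is closed second, by ring-closing metathesis at C8=C9 on the intact cyclopentanone (ring A).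
5. Ring A is bought as 3-ethoxycyclopentenone. C1, C5 and C6 are set in one flask by catalytic asymmetric methyl conjugate addition followed by an anti-aldol reaction with 3-methylbut-3-enal.

Numbering used (daucane): C1 = quaternary ring-fusion carbon (CH3); C2, C3 = CH2; C4 = carbinol carbon bearing i-Pr; C5 = ring-fusion CH; C6 = CH–O-acyl; C7 = CH2; C8 = C(CH3)(OH); C9 = CH(OH); C10 = CH2. α is the face opposite the C1 methyl group.

Assumption: L* is a 1-mesityl-4,5-diphenyl-3-(2-sulfonatophenyl)imidazolinium zwitterion, used as the antipode that delivers CH3 to the Si face of C3 of enone 3 (both antipodes come from commercial (R,R)- or (S,S)-1,2-diphenylethane-1,2-diamine).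

## Route

Step 1
Reactants: 1 3-ethoxycyclopent-2-en-1-one
Product: 3 3-allylcyclopent-2-en-1-one, via 1-allyl-3-ethoxycyclopent-2-en-1-ol 2 (not isolated)
Conditions: allylMgBr (1.2 equiv), Et2O, −78 → 0 °C; then 1 M HCl, 0 °C, 20 min
Reagents that add atoms: allylmagnesium bromide, C=CC[Mg]Br; water, O
Why: Stork–Danheiser sequence: 1,2-addition of the Grignard reagent to the vinylogous ester gives 2, which on brief cold acid treatment ionises, takes up water at the ethoxy-bearing carbon and loses ethanol, so the carbonyl group is transposed and the β-allyl enone results (no stereocentre; short acid contact keeps the skipped diene out of conjugation).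

Step 2
Reactants: 4 3-methylbut-3-en-1-ol
Product: 5 3-methylbut-3-enal
Conditions: Dess–Martin periodinane (1.1 equiv), CH2Cl2, 0 °C → rt, 1 h; cold aqueous wash, dried CH2Cl2 solution used at once
Reagents that add atoms: none
Why: Dess–Martin oxidation is neutral, fast and non-enolising, so the β,γ-unsaturated aldehyde forms without migration of the double bond to prenal (no stereocentre).

Step 3
Reactants: 3 3-allylcyclopent-2-en-1-one; 5 3-methylbut-3-enal
Product: 7 (2S,3R)-3-allyl-2-[(1S)-1-hydroxy-3-methylbut-3-enyl]-3-methylcyclopentan-1-one, via dimethylaluminium enolate 6 (not isolated)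
Conditions: Cu(OTf)2 (5 mol %), silver carbene complex made from Ag2O and L* (2.5 mol %), Me3Al (2 equiv), THF, −78 °C, 24 h; then 5 (4 equiv), −78 → −40 °C; aq. potassium sodium tartrate; chromatography
Reagents that add atoms: trimethylaluminium, C[Al](C)C
Why: Copper-catalysed asymmetric conjugate addition followed by an aldol reaction in the same flask: the chiral carbene–copper methyl species delivers CH3 to the Si face of C3 of 3 and sets the quaternary C1 (R), and the regiodefined E-enolate 6 adds to 5 through a closed Zimmerman–Traxler chair (anti aldol) on the face carrying the small CH3 group, anti to the allyl chain, which sets C5 (S) and C6 (S).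

Step 4
Reactants: 7 (2S,3R)-3-allyl-2-[(1S)-1-hydroxy-3-methylbut-3-enyl]-3-methylcyclopentan-1-one
Product: 8 (3aS,4S,8aR)-4-hydroxy-6,8a-dimethyl-2,3a,4,5,8,8a-hexahydroazulen-3(1H)-one
Conditions: second-generation Hoveyda–Grubbs catalyst (3 mol %), CH2Cl2 (5 mM), 40 °C
Reagents that add atoms: none
Why: Ring-closing metathesis of the monosubstituted and the 1,1-disubstituted alkene closes ring B as the trisubstituted C8=C9 cycloheptene, driven by loss of ethene; the ketone and free hydroxyl are tolerated and no stereocentre is touched.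

Step 5
Reactants: 8 (3aS,4S,8aR)-4-hydroxy-6,8a-dimethyl-2,3a,4,5,8,8a-hexahydroazulen-3(1H)-one
Product: 9 (3R,3aS,4S,8aR)-6,8a-dimethyl-3-(propan-2-yl)-1,2,3,3a,4,5,8,8a-octahydroazulene-3,4-diol (jaeschkeanadiol)
Conditions: LaCl3·2LiCl (1.1 equiv), THF, rt, 1 h; then i-PrMgCl (3 equiv), −20 → 0 °C; H2O quench
Reagents that add atoms: isopropylmagnesium chloride, CC(C)[Mg]Cl
Why: Lanthanide-promoted Grignard 1,2-addition: LaCl3·2LiCl activates the carbonyl group and damps the basicity of i-PrMgCl, so addition beats enolisation, β-hydride reduction and retro-aldol cleavage, and the nucleophile enters the C6-alkoxide-chelated ketone from the α-face, opposite the angular C1 methyl group, which sets C4 (R, 4β-OH).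

Step 6
Reactants: 9 jaeschkeanadiol; 10 4-(4,4,5,5-tetramethyl-1,3,2-dioxaborolan-2-yl)benzoic acid
Product: 11 (3R,3aS,4S,8aR)-3-hydroxy-6,8a-dimethyl-3-(propan-2-yl)-1,2,3,3a,4,5,8,8a-octahydroazulen-4-yl 4-(4,4,5,5-tetramethyl-1,3,2-dioxaborolan-2-yl)benzoate
Conditions: 10 (2 equiv), DCC (2.2 equiv), DMAP (0.3 equiv), toluene, 60 °C, 16 h
Reagents that add atoms: none
Why: Steglich esterification: the DMAP-activated acyl group reaches only the secondary 6α-OH while the tertiary 4β-OH is inert, the C6–O bond is not broken so its configuration is retained, and the pinacol boronate (a latent phenol that can neither be acylated nor transfer an acyl group) survives.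

Step 7
Reactants: 11 jaeschkeanadiol 6-O-[4-(pinacolboryl)benzoate]
Product: 14 (3R,3aS,4S,6S,7S,8aR)-3,6,7-trihydroxy-6,8a-dimethyl-3-(propan-2-yl)decahydroazulen-4-yl 4-hydroxybenzoate (target), via ferutinin 12 (not isolated), via ferutinin 8α,9α-epoxide 13 (not isolated)
Conditions: CH3ReO3 (3 mol %), 30 % aq. H2O2 (4 equiv), t-BuOH–H2O 4:1, 0 °C → rt, 12 h (no pyridine, no buffer)
Reagents that add atoms: hydrogen peroxide, OO; water, O
Why: Proposed new method: a one-flask triple oxygenation in which unbuffered CH3ReO3/H2O2 (i) turns the aryl–B bond into the phenol C–O bond by peroxide addition to boron and 1,2-aryl shift, (ii) transfers oxygen from the bulky diperoxo complex CH3ReO(O2)2·H2O to the open α-face of C8=C9 (in the chair cycloheptene the β-face is flanked by the axial C1 methyl group and axial H6), and (iii) lets the acidic, Lewis-acidic rhenium aqua species open the epoxide with water at the tertiary, cation-stabilising C8 from the β-face with inversion (trans-diaxial opening; attack at C9 would run syn-axial to the C1 methyl group), so that C9 (S, 9α-OH) and C8 (S, 8β-OH) are set in one operation; using a 4-boronobenzoate as a latent 4-hydroxybenzoate that is unmasked by the same oxidant that builds the anti-diol has not been described, and the closest known reaction types are peroxide ipso-hydroxylation of arylboronates and rhenium-catalysed alkene epoxidation followed by hydrolytic ring opening.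

## Compound list
1 | 3-ethoxycyclopent-2-en-1-one | CCOC1=CC(=O)CC1 | starting material
2 | 1-allyl-3-ethoxycyclopent-2-en-1-ol (racemic, not isolated) | C=CCC1(O)CCC(OCC)=C1 | intermediate
3 | 3-allylcyclopent-2-en-1-one | C=CCC1=CC(=O)CC1 | intermediate
4 | 3-methylbut-3-en-1-ol (isoprenol) | CC(=C)CCO | starting material
5 | 3-methylbut-3-enal | CC(=C)CC=O | intermediate
6 | dimethylaluminium (R)-3-allyl-3-methylcyclopent-1-en-1-olate (not isolated) | C[C@]1(CC=C)CCC(O[Al](C)C)=C1 | intermediate
7 | (2S,3R)-3-allyl-2-[(1S)-1-hydroxy-3-methylbut-3-enyl]-3-methylcyclopentan-1-one | O=C1CC[C@](C)(CC=C)[C@H]1[C@@H](O)CC(C)=C | intermediate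
8 | (3aS,4S,8aR)-4-hydroxy-6,8a-dimethyl-2,3a,4,5,8,8a-hexahydroazulen-3(1H)-one (trans-fused, 6α-OH) | O=C1CC[C@]2(C)CC=C(C)C[C@H](O)[C@H]21 | intermediate
9 | (3R,3aS,4S,8aR)-6,8a-dimethyl-3-(propan-2-yl)-1,2,3,3a,4,5,8,8a-octahydroazulene-3,4-diol (jaeschkeanadiol) | CC(C)[C@]1(O)CC[C@]2(C)CC=C(C)C[C@H](O)[C@H]21 | intermediate
10 | 4-(4,4,5,5-tetramethyl-1,3,2-dioxaborolan-2-yl)benzoic acid | OC(=O)c1ccc(cc1)B2OC(C)(C)C(C)(C)O2 | starting material
11 | jaeschkeanadiol 6-O-[4-(4,4,5,5-tetramethyl-1,3,2-dioxaborolan-2-yl)benzoate] | CC(C)[C@]1(O)CC[C@]2(C)CC=C(C)C[C@H](OC(=O)c3ccc(cc3)B4OC(C)(C)C(C)(C)O4)[C@H]21 | intermediate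
12 | ferutinin (jaeschkeanadiol 6-O-(4-hydroxybenzoate), not isolated) | CC(C)[C@]1(O)CC[C@]2(C)CC=C(C)C[C@H](OC(=O)c3ccc(O)cc3)[C@H]21 | intermediate
13 | ferutinin 8α,9α-epoxide, (1R,4R,5S,6S,8R,9S) in daucane numbering (not isolated) | CC(C)[C@]1(O)CC[C@]2(C)C[C@@H]3O[C@]3(C)C[C@H](OC(=O)c4ccc(O)cc4)[C@H]21 | intermediate
14 | (3R,3aS,4S,6S,7S,8aR)-3,6,7-trihydroxy-6,8a-dimethyl-3-(propan-2-yl)decahydroazulen-4-yl 4-hydroxybenzoate | CC(C)[C@]1(O)CC[C@]2(C)C[C@H](O)[C@@](C)(O)C[C@H](OC(=O)c3ccc(O)cc3)[C@H]21 | target

## Step count and risks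
Total step count: 7.
Longest linear sequence: 6 (steps 1, 3, 4, 5, 6, 7). Step 2 is a one-step side branch.

**Step 7 (the proposed new step).**
- Risks: incomplete hydrolysis of 13; E1-type loss of a proton to the 8(14)-en-9-ol; rearrangement to the C9 ketone; transannular attack of the 4β-OH on C8; some β-epoxide.
- Fallback, known chemistry only, sets out from 9 and comes back at 13. VO(acac)2 (2 mol %)/t-BuOOH (CH2Cl2, 0 °C) epoxidises 9 under direction of the homoallylic 6α-OH, which secures the α-face, and gives 8α,9α-epoxyjaeschkeanadiol F4.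
- DCC/DMAP coupling with 10 gives 8α,9α-epoxyjaeschkeanadiol 6-O-[4-(pinacolboryl)benzoate] F5.
- NaBO3·4H2O (THF–H2O, rt) unmasks the phenol and gives isolated 13. HClO4 (5 mol %) in THF–H2O at 0 °C then opens 13 at C8 with inversion to 14.

**Step 3.**
- Risks: excess Me3Al competes with enolate 6 for aldehyde 5; the hindered aluminium enolate may be sluggish; the methyl-versus-allyl face preference may be modest; 3 may drift into conjugation.
- Fallback sets out from 3 and comes back at 7. The methyl addition is run as before, but 6 is quenched with Et3SiOTf (−78 °C) and isolated, free of aluminium alkyls, as (R)-[(3-allyl-3-methylcyclopent-1-en-1-yl)oxy]triethylsilane F1.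
- MeLi (THF, 0 °C) cleaves the Si–O bond to lithium (R)-3-allyl-3-methylcyclopent-1-en-1-olate F2. This is cooled to −78 °C and treated with 5 for a few minutes, giving 7 by a closed-transition-state lithium aldol reaction.

**Step 5.**
- Risks: enolisation, β-hydride reduction or retro-aldol cleavage instead of addition to the hindered α-branched ketone.
- Fallback sets out from 8 and comes back at 9. Isopropenylmagnesium bromide/CeCl3 (THF, −78 °C) is a smaller, less basic sp2 nucleophile with no β-hydride to transfer. It adds from the same α-face to give (3S,3aS,4S,8aR)-6,8a-dimethyl-3-(prop-1-en-2-yl)-1,2,3,3a,4,5,8,8a-octahydroazulene-3,4-diol F3.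
- H2 (1 atm) over RhCl(PPh3)3 in benzene–EtOH saturates the 1,1-disubstituted alkene faster than the trisubstituted ring alkene and gives 9.

## Further compounds
F1 | step 3 | (R)-[(3-allyl-3-methylcyclopent-1-en-1-yl)oxy]triethylsilane | C[C@]1(CC=C)CCC(O[Si](CC)(CC)CC)=C1
F2 | step 3 | lithium (R)-3-allyl-3-methylcyclopent-1-en-1-olate | C[C@]1(CC=C)CCC([O-])=C1.[Li+]
F3 | step 5 | (3S,3aS,4S,8aR)-6,8a-dimethyl-3-(prop-1-en-2-yl)-1,2,3,3a,4,5,8,8a-octahydroazulene-3,4-diol | CC(=C)[C@]1(O)CC[C@]2(C)CC=C(C)C[C@H](O)[C@H]21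
F4 | step 7 | 8α,9α-epoxyjaeschkeanadiol | CC(C)[C@]1(O)CC[C@]2(C)C[C@@H]3O[C@]3(C)C[C@H](O)[C@H]21
F5 | step 7 | 8α,9α-epoxyjaeschkeanadiol 6-O-[4-(pinacolboryl)benzoate] | CC(C)[C@]1(O)CC[C@]2(C)C[C@@H]3O[C@]3(C)C[C@H](OC(=O)c4ccc(cc4)B5OC(C)(C)C(C)(C)O5)[C@H]21
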